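The substrate units in the flask add up to the charge at each moment, with one self-condensation product counted as two, so I looked for a ratio that holds still while they move.

    substrate ⇌ target (K1 = 0.0825, k1 = 4.56 × 10⁻⁴ s⁻¹)
    target → over-reaction product (k2 = 1.68 × 10⁻⁴ s⁻¹)
    2 substrate → self-condensation product (k3 = 5.76 × 10⁻⁵ L mol⁻¹ s⁻¹)

substrate 1.0 M; time 3.0 h

- percent here means substrate units held: one self-condensation product counts as two
- for a step with 2 of a species take k times the square, and two of it per event
- the reaction counts as stopped when no species that holds the substrate changes by six tenths of a point or more over the second half of the time
- run time (flask): 3.0 h

- why nothing more happens at 3.0 h, or that something still does (all of the substrate has reacted / it is still moving / forward and back rates have come level)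
- how much of the substrate has reacted by 3.0 h
- how much target there is at 3.0 h, in percent of the substrate charged

Did the exchange hold? Its relaxation half-life was 1.93 min, shorter than the 1.1 h half-life of target by step 2. So I took target as 0.0825 times substrate once the exchange had relaxed, a pre-equilibrium, and the charge split into 0.924 M substrate plus its target.

Where did the flask head? Steps 2 and 3 run one way, so the end state was no balance of the exchange.

How fast did it go? Units left by a straight loss through target and a squared loss through self-condensation. I kept one number: 0.120 M, the substrate concentration at which the two losses are equal, the crossover level. The substrate after that split stood 7.70 times above it, so self-condensation led the two losses at that moment.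

For such a pair of losses, substrate/(substrate + level) decays plainly, at k2 times target's share of substrate plus target, 0.0461 h⁻¹. That fraction went from 0.885 to 0.771 by 3.0 h, which gave substrate 0.404 M. So I reckoned 59.6% reacted and 3.33% target. At 1.50 h the same rule gave 0.570 M, so I judged the flask still moving.

The forecast said it is still moving, with 59.5% (58% to 61%) reacted and 3.3% (3.1% to 3.5%) target, holding that “target simply tracks the substrate as it falls”.

The simulation gave 59.5% reacted and 3.27% target: it is still moving. The largest share moved 17 percentage points over the last 1.50 h. The substrate left in the flask, 0.405 M, stood 3.36 times above the crossover level. For the neighbouring flask read at 12.0 h, the rule gave 12.5% of the charge as substrate, and that flask held 13%.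

Its constants are invented, and the outcome is calculated.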